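# Lehualide E: synthesis proposal

## The problem

1. Lehualide E (14) is an achiral C24 compound. It is a 2H-pyran-2-one ring (O1, C2=O, C3–OCH3, C4–OCH3, C5–CH3, C6) that carries at C6 the chain C1′H2–C2′H=C3′(CH3)–(CH2)6–C6H5.
2. No ring carbon bears hydrogen, so every substituent must be placed by construction, and C5 and C6 differ only as methyl against methylene.
3. The 3,4-dimethoxy pattern is that of a 4-hydroxy-2-pyranone with an ambident anion, so late O-methylation can end on the C2 oxygen and give the isomeric 4-pyranone.
4. There is no stereocentre. The only stereochemical element is the E geometry of C2′=C3′. The two groups on C3′ (CH3, CH2R) are too alike for thermodynamic or Wittig-type control, so the geometry must come from a stereospecific addition to an alkyne and then be carried with retention.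
5. C1′H2 is both allylic and vinylogously α to the lactone carbonyl (C1′–C6=C5–C4=C3–C2=O). Bases and strong acids will therefore move C2′=C3′ into conjugation, and the skipped diene must appear late under nearly neutral conditions.
6. The phenylhexyl tail is inert and poses no problem.
7. The feature that opens the key step is the triad C5(CH3)=C6(O1)–C1′H2. An enol-ester carbon between a methyl-bearing sp2 carbon and a methylene is a carboxylic acid added to the central carbon of an allene C5=C6=C1′. An allene with a fully substituted C5 and a new carbon group on C1′ is the SN2′ product of a tertiary propargylic carboxylate.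
8. C2, C3 and C4 hold that carboxylate cis to C5, so the propargylic ester is itself a ring, the butenolide O1–C2–C3=C4–C5. The pyranone ring of 14 is this furanone ring with O1 moved from C5 to C6.

## Retrosynthesis

**O1–C6 (14 ⇒ 13 ⇒ 12).**
- The enol-ester bond O1–C6 is cut and one hydrogen goes from C1′ back to oxygen. This gives the alkylidenepyranol 13 and then the (2Z)-2-en-4,5-dienoic acid 12.
- The neighbouring cut O1–C2 would give a δ-keto acid whose ketone is β,γ-unsaturated and enolises toward C1′. The chosen cut leaves no carbonyl next to C1′.
- 12 is an isomer of 14, so size does not change, but the ring problem becomes an allene problem.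
- The forward reaction must close the six-membered and not the five-membered ring, and must put the last proton on C1′.

**C1′–C2′, with O1 returned to C5 (12 ⇒ 7 + 11).**
- The bond between the allene terminus and the alkenyl carbon is cut, and the carboxylate is reattached at C5. This gives the ethynylbutenolide 7 and the alkenylalane 11.
- A cut at C6–C1′ would need a metalated or halogenated pyranone. A cut at C3′–C4′ would leave the alkene geometry open.
- The chosen cut splits C24 into C9 and C15. It keeps both methoxy groups and the Z relation of C2 and C5 locked in a small ring, and it joins an sp2 carbon of fixed geometry.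
- The forward reaction must be SN2′-selective and must retain the alkenyl configuration.

**C3′–CH3 and C2′–Al (11 ⇒ 10).**
- Methyl and aluminium are removed from the same face of the alkene, which leaves the terminal alkyne 10.
- Carbonyl olefination at C2′=C3′ offers no geometric bias, whereas syn-methylalumination does.
- The precursor has no stereochemical element.
- The forward reaction must put methyl on the inner carbon.

**C(sp)–C(sp3) in 10 (10 ⇒ 8 + 9).**
- The bond between the propargylic methylene and the alkyne is cut to the primary bromide 8 and the acetylide 9. Both are commercial.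
- Any other cut of the saturated chain would need two functionalised fragments.
- The forward step is a plain SN2 reaction.

**O–CH3 at C4 (7 ⇒ 6).**
- The C4 methyl ether is cut to the 3-methoxytetronic acid 6.
- The methylation problem of the pyranone is moved onto a tetronic acid, where the vinylogous carboxylate oxygen at C4 is the known site of O-alkylation.
- It is settled before any sensitive group exists.

**C3–C4 (6 ⇒ 5).**
- The ring is opened between the methoxy-bearing carbon and the enol carbon, which gives the diester 5.
- This cut uses the only enolisable CH2 of 5 and the only ester within reach, so the forward Dieckmann closure has no regiochemical choice.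

**Acyl C2–O1 (5 ⇒ 3 + 4).**
- The ester bond is cut to the tertiary propargylic alcohol 3 and the acid chloride 4.
- 4 brings in C2, C3 and the C3 methoxy group in one commercial piece.

**C5–C(sp) (3 ⇒ 1 + 2).**
- The bond from the carbinol carbon to the alkyne is cut to the α-keto ester 1 and the alkynyl Grignard reagent 2.
- 1 supplies C4, C5 and the C5 methyl group.
- The forward reaction only has to prefer the ketone to the ester. A racemic centre is acceptable because it vanishes in the key step.

## Roads not taken

**Alternative 1: the obvious, polyketide-type route.**
- Cut: O1–C2 and the C4 O–CH3 bond.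
- Forward key step: base-induced lactonisation of the 3,5-dioxo ester A1 to the 4-hydroxy-2-pyranone A2, followed by O-methylation.
- A1 contains a β,γ-unsaturated ketone whose C6 methylene is its most acidic unblocked position. The Claisen chemistry that builds A1 and the base that closes A2 therefore both invite migration of the alkene into conjugation.
- The anion of A2 is ambident, and methylation can also give the 4-pyranone A3.
- The sequence is linear and carries the sensitive chain through every basic step.
- The chosen plan fixes both methyl ethers on a C9 ring and creates C1′H2 in the last event.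

**Alternative 2: the squarate route.**
- Cut: O1–C6 again, but traced back to a four-membered ring.
- Forward key step: thermal 4π opening of the 4-acyl-4-methylcyclobutenone A6 to an acylvinylketene, then 6π oxa-closure. Both methoxy groups would come from dimethyl squarate A4.
- The cascade is neutral and attractive, but A6 is out of reach in few steps. Its quaternary carbon has to be made from the methyl adduct A5 by replacing a tertiary hydroxyl with an acyl anion equivalent.
- Ionisation of A5 gives an oxocyclobutenyl cation that loses a methyl group to give the dione A7 or is attacked at the wrong terminus.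
- Enolate chemistry at that carbon would pass through an antiaromatic oxycyclobutadiene.
- A β,γ-unsaturated acyl anion equivalent would itself cost several steps. The run-up would consume what the cascade gains.

**Alternative 3: alkyne annulation.**
- Cut: C4–C5 and O1–C6 together.
- Forward key step: oxidative C–H annulation (Rh or Ru) of the acrylic acid A8 with the skipped enyne A9.
- The two alkyne carbons of A9 carry CH3 and CH2R, with neither steric nor electronic bias, so the regioisomer A10 must be expected beside 14.
- The 1,4-enyne is exposed to a metal hydride-forming medium and an external oxidant.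
- A8 itself has to be made.
- In the chosen plan the assignment of C5 and C6 follows from connectivity and not from a selectivity.

Key step: step 6

Assumption: 14 has no stereocentre, so "single enantiomer" is read as the single (E) isomer of the given SMILES. The racemic intermediates 3, 5, 6, 7 and 12 lose their stereogenic units in step 6.

## Route

Step 1
Reactants: 1 methyl pyruvate; 2 ethynylmagnesium bromide
Product: 3 methyl (±)-2-hydroxy-2-methylbut-3-ynoate
Conditions: THF, −78 °C; then 1 M HCl, 0 °C
Reagents that add atoms: none
Why: 1,2-Addition of an alkynyl Grignard reagent to an α-keto ester, whose ketone is far more electrophilic than its ester at low temperature. The new centre (later C5) is formed racemic on purpose, because step 6 erases it.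

Step 2
Reactants: 3 methyl (±)-2-hydroxy-2-methylbut-3-ynoate; 4 methoxyacetyl chloride
Product: 5 methyl (±)-2-[(methoxyacetyl)oxy]-2-methylbut-3-ynoate
Conditions: pyridine, DMAP (cat.), CH2Cl2, 0 °C → rt
Reagents that add atoms: none
Why: DMAP-catalysed O-acylation of a tertiary alcohol with a reactive acid chloride. Pyridine instead of a trialkylamine keeps dehydrochlorination to the ketene low.

Step 3
Reactants: 5 methyl (±)-2-[(methoxyacetyl)oxy]-2-methylbut-3-ynoate
Product: 6 (±)-5-ethynyl-4-hydroxy-3-methoxy-5-methylfuran-2(5H)-one
Conditions: LiHMDS (3 equiv), THF, −78 → 0 °C; then 1 M HCl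
Reagents that add atoms: none
Why: Dieckmann condensation of an α-acyloxy ester, the standard entry to 3-alkoxytetronic acids. The only enolate available attacks the neighbouring methyl ester (5-exo-trig), and the acidic product is shielded as its lithium salt. The extra base covers the alkyne C–H.

Step 4
Reactants: 6 (±)-5-ethynyl-4-hydroxy-3-methoxy-5-methylfuran-2(5H)-one
Product: 7 (±)-5-ethynyl-3,4-dimethoxy-5-methylfuran-2(5H)-one
Conditions: Me2SO4, K2CO3, acetone, rt
Reagents that add atoms: dimethyl sulfate, COS(=O)(=O)OC
Why: O-Alkylation of a tetronate anion with a hard methylating agent. As in the 2,3-di-O-alkylation of ascorbic acid, the vinylogous carboxylate oxygen at C4 is the reacting site, and C3 is blocked by its methoxy group.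

Step 5
Reactants: 8 (6-bromohexyl)benzene; 9 lithium acetylide–ethylenediamine complex
Product: 10 oct-7-yn-1-ylbenzene
Conditions: DMSO, 0 °C → rt
Reagents that add atoms: none
Why: SN2 alkylation of lithium acetylide with an unhindered primary bromide in a dipolar aprotic solvent.

Step 6
Reactants: 10 oct-7-yn-1-ylbenzene; 7 (±)-5-ethynyl-3,4-dimethoxy-5-methylfuran-2(5H)-one
Product: 14 lehualide E, via alkenylalane 11 (not isolated), via allenic acid 12 (not isolated), via alkylidenepyranol 13 (not isolated)
Conditions: (i) Me3Al (2 equiv), Cp2ZrCl2 (0.2 equiv), CH2Cl2, 0 °C → rt, then volatiles off in vacuo; (ii) 7, Pd(PPh3)4 (5 mol %), THF, 0 °C → rt; (iii) aq. NaH2PO4/Rochelle salt, 0 °C, extraction; (iv) Et3N (0.2 equiv), toluene, 40 °C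
Reagents that add atoms: trimethylaluminium, C[Al](C)C
Why: Proposed new method: Zr-catalysed syn-methylalumination (Negishi carboalumination) of the terminal alkyne 10 places CH3 on C3′ and Al on C2′ on the same face, so 11 carries the E geometry of the target before any coupling. Pd(0), with the Lewis-acidic alane on the lactone carbonyl, ionises the tertiary propargylic C5–O1 bond of 7 in the SN2′ sense to a σ-allenylpalladium carboxylate; transmetalation from 11 and reductive elimination, both with retention at C2′, make the C1′–C2′ bond and leave the aluminium salt of 12, which the buffered work-up sets free. In 12 the carboxyl group and the allene are locked cis on the former ring alkene C3=C4, so O=C2–C3=C4–C5=C6 is a 1-oxatriene that closes the O1–C6 bond by a thermal 6π oxa-electrocyclisation (formally 6-endo attack on the central allene carbon) to 13, and an amine-relayed proton shift from O–H to C1′ gives the aromatic pyranone 14; the net result is a 1,2-shift of the lactone oxygen from C5 to C6, a five- to six-membered ring expansion. Closest known reaction types are the Pd-catalysed coupling of 2-methylalkenylalanes with allylic esters, the Pd- or Cu-mediated SN2′ conversion of propargylic esters and ethynyl lactones into allenes and allenic acids, the fast oxa-6π closure of (Z)-2,4,5-trienals and -trienones to 2-alkylidene-2H-pyrans, and 2-pyranone formation from (Z)-β-iodoacrylic acids and allenylstannanes; their union on an ethynylbutenolide is new. No stereocentre is created: the centre C5 of 7 and the axis of 12 are both erased, so racemic 7 suffices, and the only stereo-element, E-C2′=C3′, is set by the syn addition. Selectivity needed: alkenyl rather than methyl transfer from Al (sp2 groups transmetalate first), allene rather than alkyne product (terminal alkyne, tertiary carbon and a hard nucleophile all favour the allenyl–Pd path), and six- rather than five-ring closure (re-closure at C5 would need protonation of the central allene carbon, gives no aromatic product and finds no π-acid in the medium). The last proton has to go to C1′ and not to C3′: under weak-base relay it is delivered to the anion of 13, a pentadienyl-type system C5=C6–C1′–C2′=C3′ whose central carbon is protonated fastest, which gives the skipped diene. Closure at or below 40 °C should outrun the [1,5]-hydrogen shift open to the vinylallene, which as a rule needs higher temperature.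

## Compound list

1 | methyl pyruvate | COC(=O)C(C)=O | starting material
2 | ethynylmagnesium bromide | C#C[Mg]Br | starting material
3 | methyl (±)-2-hydroxy-2-methylbut-3-ynoate | COC(=O)C(C)(O)C#C | intermediate
4 | methoxyacetyl chloride | COCC(=O)Cl | starting material
5 | methyl (±)-2-[(methoxyacetyl)oxy]-2-methylbut-3-ynoate | COCC(=O)OC(C)(C#C)C(=O)OC | intermediate
6 | (±)-5-ethynyl-4-hydroxy-3-methoxy-5-methylfuran-2(5H)-one | COC1=C(O)C(C)(C#C)OC1=O | intermediate
7 | (±)-5-ethynyl-3,4-dimethoxy-5-methylfuran-2(5H)-one | COC1=C(OC)C(C)(C#C)OC1=O | intermediate
8 | (6-bromohexyl)benzene | BrCCCCCCc1ccccc1 | starting material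
9 | lithium acetylide–ethylenediamine complex | [Li+].[C-]#C.NCCN | starting material
10 | oct-7-yn-1-ylbenzene | C#CCCCCCCc1ccccc1 | intermediate
11 | dimethyl[(1E)-2-methyl-8-phenyloct-1-en-1-yl]alane | C[Al](C)/C=C(\C)CCCCCCc1ccccc1 | intermediate
12 | (2Z,7E)-2,3-dimethoxy-4,8-dimethyl-14-phenyltetradeca-2,4,5,7-tetraenoic acid (racemic allene axis) | OC(=O)/C(OC)=C(OC)\C(C)=C=C/C=C(\C)CCCCCCc1ccccc1 | intermediate
13 | 3,4-dimethoxy-5-methyl-6-[(2E)-3-methyl-9-phenylnon-2-en-1-ylidene]-6H-pyran-2-ol | OC1=C(OC)C(OC)=C(C)C(=C/C=C(\C)CCCCCCc2ccccc2)O1 | intermediate
14 | lehualide E, 3,4-dimethoxy-5-methyl-6-[(2E)-3-methyl-9-phenylnon-2-en-1-yl]-2H-pyran-2-one | COc1c(C)c(C/C=C(\C)CCCCCCc2ccccc2)oc(=O)c1OC | target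

## Step count and least certain steps

Total step count: 6.
Longest linear sequence: 5 (steps 1, 2, 3, 4, 6).

**Step 6 (key step, Proposed new method).**

Three processes are most likely to go wrong.
- Ionisation of the lactone C5–O1 bond may be slow. The alane would then be used up by protonolysis at the alkyne C–H, or the allenylpalladium species would drift into β-hydride elimination from the C5 methyl group.
- After coupling, ring closure may be too slow, so that the [1,5]-hydrogen shift of the vinylallene or re-closure at C5 competes.
- The last proton may be delivered to C3′ instead of C1′, which moves the alkene into conjugation with the ring.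

The fallback uses known chemistry only. It sets out from 7 and comes back at 14.
- Carbonyl-assisted Markovnikov hydration of the alkyne of 7 (Au(I) or Hg(II), wet dioxane) gives (±)-5-acetyl-3,4-dimethoxy-5-methylfuran-2(5H)-one F1.
- Samarium diiodide cleaves the C5–O bond of this α-acyloxy ketone to (±)-(Z)-2,3-dimethoxy-4-methyl-5-oxohex-2-enoic acid F2.
- Acid-catalysed enol lactonisation (Ac2O, cat. TsOH) gives 3,4-dimethoxy-5,6-dimethyl-2H-pyran-2-one F3.
- Radical bromination (NBS) at the C6 methyl group, whose radical is conjugated through the whole dienyl lactone, gives 6-(bromomethyl)-3,4-dimethoxy-5-methyl-2H-pyran-2-one F4.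
- Pd(0)-catalysed coupling of F4 with the alane 11, made from 10 as in step 6, gives 14.

This path forms the pyranone first and joins the chain at C1′–C2′ by an ordinary alkenyl–benzylic-type coupling.

**Step 3.**

The lithium enolate of 5 is the enolate of a propargylic glycolate-type ester. It may drift into a [3,3] rearrangement, or lose the acyl group back to the alkoxide of 3, before it reaches the methyl ester. The alkyne C–H also competes for base.

The fallback sets out from 3 and comes back at 6, with the order of bond formation reversed.
- An excess of the lithium enolate of methyl methoxyacetate attacks the ester of 3, whose hydroxyl group is masked as its lithium alkoxide. This intermolecular Claisen condensation gives methyl 4-hydroxy-2-methoxy-4-methyl-3-oxohex-5-ynoate F5.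
- F5 lactonises on acidification to 6.
- Compound 5 is bypassed.

**Step 4.**

The tetronate anion is ambident. Methyl transfer to the lactone carbonyl oxygen or to C3 would waste material and give isomers that are hard to separate.

The fallback sets out from 6 and comes back at 7, with the roles of nucleophile and electrophile exchanged.
- Sulfonylation of the acidic C4 hydroxyl group (TsCl, Et3N) gives (±)-2-ethynyl-4-methoxy-2-methyl-5-oxo-2,5-dihydrofuran-3-yl 4-methylbenzenesulfonate F6.
- Sodium methoxide then enters at C4 by conjugate addition–elimination.
- The new C4–O bond is thus made at carbon, and the regiochemistry follows from the position of the leaving group.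

## Further compounds

F1 | step 6 | (±)-5-acetyl-3,4-dimethoxy-5-methylfuran-2(5H)-one | COC1=C(OC)C(C)(C(C)=O)OC1=O
F2 | step 6 | (±)-(Z)-2,3-dimethoxy-4-methyl-5-oxohex-2-enoic acid | OC(=O)/C(OC)=C(OC)\C(C)C(C)=O
F3 | step 6 | 3,4-dimethoxy-5,6-dimethyl-2H-pyran-2-one | COc1c(C)c(C)oc(=O)c1OC
F4 | step 6 | 6-(bromomethyl)-3,4-dimethoxy-5-methyl-2H-pyran-2-one | COc1c(C)c(CBr)oc(=O)c1OC
F5 | step 3 | methyl 4-hydroxy-2-methoxy-4-methyl-3-oxohex-5-ynoate | COC(=O)C(OC)C(=O)C(C)(O)C#C
F6 | step 4 | (±)-2-ethynyl-4-methoxy-2-methyl-5-oxo-2,5-dihydrofuran-3-yl 4-methylbenzenesulfonate | COC1=C(OS(=O)(=O)c2ccc(C)cc2)C(C)(C#C)OC1=O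
A1 | alternative 1 | methyl (E)-2-methoxy-4,8-dimethyl-3,5-dioxo-14-phenyltetradec-7-enoate | COC(=O)C(OC)C(=O)C(C)C(=O)C/C=C(\C)CCCCCCc1ccccc1
A2 | alternative 1 | 4-hydroxy-3-methoxy-5-methyl-6-[(2E)-3-methyl-9-phenylnon-2-en-1-yl]-2H-pyran-2-one | COc1c(O)c(C)c(C/C=C(\C)CCCCCCc2ccccc2)oc1=O
A3 | alternative 1 | 2,3-dimethoxy-5-methyl-6-[(2E)-3-methyl-9-phenylnon-2-en-1-yl]-4H-pyran-4-one | COc1oc(C/C=C(\C)CCCCCCc2ccccc2)c(C)c(=O)c1OC
A4 | alternative 2 | dimethyl squarate | COC1=C(OC)C(=O)C1=O
A5 | alternative 2 | (±)-4-hydroxy-2,3-dimethoxy-4-methylcyclobut-2-en-1-one | COC1=C(OC)C(C)(O)C1=O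
A6 | alternative 2 | (±)-2,3-dimethoxy-4-methyl-4-[(E)-4-methyl-10-phenyldec-3-enoyl]cyclobut-2-en-1-one | COC1=C(OC)C(C)(C(=O)C/C=C(\C)CCCCCCc2ccccc2)C1=O
A7 | alternative 2 | 3-methoxy-4-methylcyclobut-3-ene-1,2-dione | COC1=C(C)C(=O)C1=O
A8 | alternative 3 | (Z)-2,3-dimethoxyacrylic acid | CO/C=C(OC)/C(=O)O
A9 | alternative 3 | [(E)-7-methyldodec-7-en-10-yn-1-yl]benzene | CC#CC/C=C(\C)CCCCCCc1ccccc1
A10 | alternative 3 | 3,4-dimethoxy-6-methyl-5-[(2E)-3-methyl-9-phenylnon-2-en-1-yl]-2H-pyran-2-one | COc1c(C/C=C(\C)CCCCCCc2ccccc2)c(C)oc(=O)c1OC
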